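## Structural features

The target is a 2,3-dihydrobenzofuran. Benzene ring A is fused to dihydrofuran ring B, which carries a 3-oxoprop-1-en-2-yl group (an α-substituted acrolein) at C2 and an isovalerate at C3; C5 of ring A carries a 1-(senecioyloxy)ethyl chain. C2 and C3 are adjacent stereocentres with their substituents cis (2R,3R). The third stereocentre, the (S)-carbinol carbon of the C5 side chain, is separated from them by the arene and cannot be set by relay. Several groups are fragile: the C3 ester is benzylic, ortho to O1 and next to C2–H, so ionisation and proton loss would give the aromatic benzofuran; the side-chain ester sits on a para-alkoxybenzylic carbon and can ionise with racemisation; the enal is a reactive Michael acceptor; the senecioate can move out of conjugation under base. A less obvious liability is that O1 is β to the formyl carbon, so an enolate or enamine at the carbon between them can open ring B by elimination until the methylene group is in place. The real difficulty is therefore to secure the cis-2,3 pair with an acyloxy group at C3 that must never leave, and to tell apart two secondary alcohols and one aldehyde-level carbon without protecting groups. The feature used is that the C3 oxygen, C3, C2, the enal α-carbon and the formyl carbon form a chain whose oxygen and carbonyl carbon are 1,4-related and cis on ring B, which are the atoms of a γ-butyrolactone cis-fused to ring B across C2–C3. Such a lactone descends from a butenolide whose acetal carbon becomes C3, and this carbon can be joined to the ortho carbon of ring A (C3a) by a cationic ring closure.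

## Logic of the disconnections

The exocyclic C=CH2 bond of 14 is cut first, which leads to 11 and the one-carbon unit 12. The α-methylene aldehyde is the most electrophilic group and is best made last. The forward step must methylenate through 13 faster than the enamine expels the ring oxygen, and must leave two esters alone.

The formyl C–H bond of 11 is exchanged for the C–N bond of an N-methoxy-N-methylamide, which gives 10. The amide survives transfer hydrogenation and both acylations, so it can carry the carbonyl carbon through the middle of the route. The forward reduction has to stop at the aldehyde and prefer the amide to a saturated and a conjugated ester.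

The acyl–oxygen bond of the side-chain ester of 10 is cut, giving 8 and 9. This ester lies on an easily ionised benzylic carbon, so it is attached only after every Lewis-acidic operation. The forward acylation must keep the carbinol C–O bond and the double-bond position of 9.

The carbinol C–H bond of 8 is removed, which returns the aryl methyl ketone 7. The centre is remote from C2 and C3, so a catalyst alone must set it; the ketone is also the group that restrains ring A earlier in the route. The reduction must be enantioselective and ignore the amide and the benzylic ester.

The acyl–oxygen bond of the C3 ester of 7 is cut, giving 5 and 6. Putting the isovaleryl group directly on the freed hydroxyl avoids a protecting group. The acylation must be faster than the return of 5 to the lactone.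

The amide C–N bond of 5 is cut and the C3 oxygen is reconnected to the carboxyl carbon, which gives 4. Hydroxyl, carboxyl carbon and their cis relationship collapse into one ring. The forward opening needs a reagent that makes no enolate, because the aryloxy group is β to the carbonyl.

The C3–C3a bond of the benzofuran (C8b–C8a in 4) is cut and the auxiliary alcohol is returned to the carbon that loses the arene, giving 3. This removes ring B and one stereocentre and leaves a monocyclic lactone acetal. The forward step needs a cation at the acetal carbon, capture by an arene made sluggish by its para-acetyl group, and no further ionisation of the new benzylic C–O bond.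

The aryl ether C–O bond of 3 is cut, giving 1 and 2, both purchasable. The acetal centre of 1 must send the phenoxide to the opposite face, and the conjugate addition must not revert.

## Other disconnections considered

Alternative 1: The cut passes through ring A at C3a–C4 and C5–C6, so ring B with both stereocentres comes from a carbohydrate and the benzene ring is built last. In the forward direction the 1-alkoxy-3-oxy diene A2, a vinyl-substituted furanoid glycal, would add to the ynone A3 in a Diels–Alder reaction, and the adduct would lose its alkoxy group as the alcohol to give arene A1.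
- In its favour: C2 and C3 come from the chiral pool; the electron-rich diene terminus (the future C3a) bonds to the alkyne CH, which places the acetyl group at C5 without electrophilic substitution on a deactivated ring; the side chain of A1 already carries its oxygen, so the enal needs only desilylation and oxidation.
- Against it here: A2 is an acid-labile, cross-conjugated bis-enol ether that would need a long sequence from the sugar. In the cyclohexadiene adduct the C3 ether is allylic, so its loss (towards a benzofuran) competes with loss of the alkoxy group. After A1, two protecting groups must still be exchanged for two different esters around an asymmetric reduction.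
- Comparison: on structure both plans reach a cis-2,3-dihydrobenzofuran with a 5-acetyl handle, and A1 is the better on two points, the source of absolute configuration and the absence of a methylenation beside a β-aryloxy aldehyde. On mechanism the pericyclic step does not depend on arene nucleophilicity, which is better, but both plans share the danger of eliminating the C3 oxygen. On step economy the chosen plan is shorter, since 4 is two steps from purchasable materials and the endgames are of similar length.

Alternative 2: The cut is the C2–C3 bond. The eight-membered cyclic aryl enol ether A5 would be deprotonated at its benzylic OCH2 group by an alkyllithium with a chiral bis(oxazoline) ligand, and a [2,3]-Wittig shift would contract the ring to alcohol A4.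
- In its favour: one concerted step makes the C2–C3 bond and both stereocentres; the fixed geometry of the ring enol ether should translate into the cis product; A4 has a free C3 hydroxyl ready for isovalerylation, so no lactone has to be opened. On these points it is the better plan.
- Against it here: A5 needs a medium-ring closure that includes an aryl enol ether. The absolute configuration rests on a stoichiometric external ligand distinguishing two enantiotopic protons, with [1,2]-shift and ring lithiation as competitors. The isopropenyl methyl of A4 must later be oxidised to the aldehyde, and that oxidation has to be fitted between ketal removal, ketone reduction (which an enal would not survive) and senecioylation (whose allylic methyls would compete).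
- Comparison: structurally it is the more direct route to the stereo-pair; mechanistically the auxiliary-based plan offers the safer absolute control, because 3 is a separable diastereomer; in step count the precursor synthesis and the late oxidation should make it the longer route.

Alternative 3: The cut is the O1–C2 bond. Sulfonylation of the C3 hydroxyl of chromanol A7 would trigger a 1,2-shift of the aryl ether oxygen from the quaternary carbon to C3, contracting the six-membered ring and giving ester A6 with its isopropenyl group.
- In its favour: the cis-diol pattern of A7 is of the kind that catalytic asymmetric dihydroxylation of a chromene delivers; the shift is stereospecific (inversion at the migration terminus gives the cis product); the C3 isovalerate is in place from the start. It is the equal of the chosen plan in stereochemical logic and the better in step count to the cis core.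
- Against it here: the leaving group must lie antiperiplanar to the C2–O1 bond; methyl or hydride shift and elimination compete; the para-acetyl group lowers the migratory ability of O1. The isopropenyl methyl of A6 must then be oxidised to the aldehyde in the presence of the acetyl methyl or, later, of the senecioate methyls.
- Comparison: both plans tame ring A with the acetyl group, and both risk cation chemistry at a benzylic position. The chosen plan carries the aldehyde carbon at the carboxyl level from the first step and so avoids the late C–H oxidation, which is the weakest point of A6.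

Key step: step 2

Remark on the chemistry: 1 is taken as the purchasable, diastereomerically pure (5R)-acetal. The trans adduct 3 is then (4R,5R) and lactone 4 is (3aR,8bR), which corresponds to (2R,3R) in 14, so the l-menthyl series is the correct one.

## Route

Step 1
Reactants: 1 (5R)-5-(l-menthyloxy)furan-2(5H)-one; 2 4'-hydroxyacetophenone
Product: 3 (4R,5R)-4-(4-acetylphenoxy)-5-(l-menthyloxy)dihydrofuran-2(3H)-one (trans)
Conditions: 2 (1.3 equiv), Cs2CO3 (0.2 equiv), MeCN, 0 °C → rt; AcOH quench
Reagents that add atoms: none
Why: Base-catalysed oxa-Michael addition: the phenoxide of 2 should add to C4 of the butenolide on the face opposite the bulky menthyloxy group at C5, so the new centre is (4R), trans to the acetal substituent. Catalytic base, low temperature and an acidic quench limit retro-addition and epimerisation of the acetal carbon, and any minor diastereomer is separable because of the menthyl group.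

Step 2
Reactants: 3 (4R,5R)-4-(4-acetylphenoxy)-5-(l-menthyloxy)dihydrofuran-2(3H)-one
Product: 4 (3aR,8bR)-7-acetyl-3a,8b-dihydrofuro[3,2-b]benzofuran-2(3H)-one (cis-fused tricyclic lactone)
Conditions: SnCl4 (3 equiv), CH2Cl2, −78 → −20 °C; quench at −20 °C with aq. NaHCO3
Reagents that add atoms: none
Why: SnCl4 should ionise the acetal carbon of 3 with loss of the menthyl oxygen, giving a lactone oxocarbenium ion that the ortho carbon of the neighbouring aryl ether attacks; proton loss from the arenium ion completes an intramolecular Friedel–Crafts alkylation that forms the C8a–C8b bond (C3–C3a of the benzofuran). The closest known reaction types are the Lewis-acid arylation of γ-alkoxy-γ-lactones and the acid ring closure of aryloxyacetaldehyde acetals on the way to benzofurans. Ring B closes in a 5-exo-trig mode with respect to the C=O+ bond, with the aromatic C=C inside the new ring. The new centre C8b is controlled by C3a, because two fused five-membered rings cannot be trans-fused, so the arene can only bond to the face of the cation on which its oxygen tether lies. Opening of the acetal at the ring oxygen is expected to be reversible and to return 3, so the productive channel is the one that keeps the lactone. Regiochemistry is not an issue, since the two ortho carbons are equivalent and each is ortho to the ether oxygen and meta to the acetyl group. The step must stop at the acyloxy stage: the SnCl4-bound acetyl group para to the ether oxygen weakens its donation, so the new benzylic C–O bond should not ionise at low temperature, and the cold quench removes the acid before warming. The same deactivation slows the capture, which is why an excess of SnCl4 (one equivalent is held by the ketone) and slow warming are specified.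

Step 3
Reactants: 4 (3aR,8bR)-7-acetyl-3a,8b-dihydrofuro[3,2-b]benzofuran-2(3H)-one
Product: 5 2-[(2R,3R)-5-acetyl-3-hydroxy-2,3-dihydrobenzofuran-2-yl]-N-methoxy-N-methylacetamide (cis)
Conditions: MeNH(OMe)·HCl (3 equiv), AlMe3 (3 equiv), CH2Cl2, 0 °C, premixed until gas evolution ends; then 4, 0 °C → rt; aq. potassium sodium tartrate
Reagents that add atoms: N,O-dimethylhydroxylamine hydrochloride, CNOC.Cl
Why: Aluminium-amide aminolysis of a lactone (Weinreb amidation): the Lewis-acidic aluminium amide transfers the amine to the lactone carbonyl without forming an enolate, so the β-aryloxy group is not eliminated. The C3–O bond is untouched, so both stereocentres are retained, and the premixed reagent carries little free methyl nucleophile for the aryl ketone.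

Step 4
Reactants: 5 2-[(2R,3R)-5-acetyl-3-hydroxy-2,3-dihydrobenzofuran-2-yl]-N-methoxy-N-methylacetamide; 6 3-methylbutanoyl chloride
Product: 7 (2R,3R)-5-acetyl-2-{2-[methoxy(methyl)amino]-2-oxoethyl}-2,3-dihydrobenzofuran-3-yl 3-methylbutanoate
Conditions: 6 (1.5 equiv), pyridine (3 equiv), DMAP (0.1 equiv), CH2Cl2, 0 °C, on crude 5
Reagents that add atoms: none
Why: DMAP-catalysed O-acylation of the secondary benzylic alcohol, run at once on crude 5 so that ester formation outruns re-lactonisation. The acyl group goes onto oxygen, so no stereocentre is touched.

Step 5
Reactants: 7 (2R,3R)-5-acetyl-2-{2-[methoxy(methyl)amino]-2-oxoethyl}-2,3-dihydrobenzofuran-3-yl 3-methylbutanoate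
Product: 8 (2R,3R)-5-[(1S)-1-hydroxyethyl]-2-{2-[methoxy(methyl)amino]-2-oxoethyl}-2,3-dihydrobenzofuran-3-yl 3-methylbutanoate
Conditions: RuCl(p-cymene)[(S,S)-TsDPEN] (1 mol%), HCO2H/Et3N (5:2), EtOAc, 30 °C
Reagents that add atoms: none
Why: Noyori-type asymmetric transfer hydrogenation of an aryl methyl ketone: the (S,S)-catalyst should deliver hydride to the Re face through the six-membered transition state organised by the arene C–H/π contact, giving the (S)-carbinol under catalyst control, independent of the remote ring centres. The amide and the ester are inert to the ruthenium hydride.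

Step 6
Reactants: 8 (2R,3R)-5-[(1S)-1-hydroxyethyl]-2-{2-[methoxy(methyl)amino]-2-oxoethyl}-2,3-dihydrobenzofuran-3-yl 3-methylbutanoate; 9 3-methylbut-2-enoic acid
Product: 10 (1S)-1-[(2R,3R)-2-{2-[methoxy(methyl)amino]-2-oxoethyl}-3-(3-methylbutanoyloxy)-2,3-dihydrobenzofuran-5-yl]ethyl 3-methylbut-2-enoate
Conditions: 9 (1.5 equiv), DIC (1.5 equiv), DMAP (0.2 equiv), CH2Cl2, 0 °C → rt
Reagents that add atoms: none
Why: Steglich esterification: acyl transfer to the carbinol oxygen leaves the C–O bond intact, so the (S) centre is retained. The absence of an acid chloride and of a strong base avoids vinylketene formation (deconjugation of the senecioyl group) and ionisation of the benzylic alcohol.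

Step 7
Reactants: 10 (1S)-1-[(2R,3R)-2-{2-[methoxy(methyl)amino]-2-oxoethyl}-3-(3-methylbutanoyloxy)-2,3-dihydrobenzofuran-5-yl]ethyl 3-methylbut-2-enoate
Product: 11 (1S)-1-[(2R,3R)-3-(3-methylbutanoyloxy)-2-(2-oxoethyl)-2,3-dihydrobenzofuran-5-yl]ethyl 3-methylbut-2-enoate
Conditions: Cp2Zr(H)Cl (1.6 equiv), THF, rt, 20 min; then H2O/silica
Reagents that add atoms: none
Why: Chemoselective amide-to-aldehyde reduction with Cp2Zr(H)Cl: the amide oxygen binds zirconium, hydride is delivered once, and the aldehyde is released only on work-up, so over-reduction is not expected. Esters and the trisubstituted conjugated alkene react much more slowly with this reagent.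

Step 8
Reactants: 11 (1S)-1-[(2R,3R)-3-(3-methylbutanoyloxy)-2-(2-oxoethyl)-2,3-dihydrobenzofuran-5-yl]ethyl 3-methylbut-2-enoate; 12 formaldehyde (37% aqueous)
Product: 14 (1S)-1-[(2R,3R)-3-(3-methylbutanoyloxy)-2-(3-oxoprop-1-en-2-yl)-2,3-dihydrobenzofuran-5-yl]ethyl 3-methylbut-2-enoate (CNP0325942.1), via pyrrolidinomethyl Mannich base 13 (not isolated)
Conditions: 12 (1.2 equiv), pyrrolidine (10 mol%), EtCO2H (10 mol%), i-PrOH, 45 °C
Reagents that add atoms: none
Why: Amine-catalysed α-methylenation: the enamine of 11 undergoes a Mannich reaction with the iminium ion of 12 to give 13, which loses pyrrolidine by elimination to the α-methylene aldehyde. The α-centre of 13 is transient, and once the methylene group is in place no α-hydrogen remains, so ring B can no longer open by β-elimination.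

## Compound list

1 | (5R)-5-{[(1R,2S,5R)-5-methyl-2-(propan-2-yl)cyclohexyl]oxy}furan-2(5H)-one | O=C1C=C[C@H](O[C@@H]2C[C@H](C)CC[C@H]2C(C)C)O1 | starting material
2 | 1-(4-hydroxyphenyl)ethanone (4'-hydroxyacetophenone) | CC(=O)c1ccc(O)cc1 | starting material
3 | (4R,5R)-4-(4-acetylphenoxy)-5-(l-menthyloxy)dihydrofuran-2(3H)-one | O=C1C[C@@H](Oc2ccc(C(C)=O)cc2)[C@H](O[C@@H]2C[C@H](C)CC[C@H]2C(C)C)O1 | intermediate
4 | (3aR,8bR)-7-acetyl-3a,8b-dihydrofuro[3,2-b]benzofuran-2(3H)-one | O=C1C[C@H]2Oc3ccc(C(C)=O)cc3[C@H]2O1 | intermediate
5 | 2-[(2R,3R)-5-acetyl-3-hydroxy-2,3-dihydrobenzofuran-2-yl]-N-methoxy-N-methylacetamide | CON(C)C(=O)C[C@H]1Oc2ccc(C(C)=O)cc2[C@H]1O | intermediate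
6 | 3-methylbutanoyl chloride | CC(C)CC(=O)Cl | starting material
7 | (2R,3R)-5-acetyl-2-{2-[methoxy(methyl)amino]-2-oxoethyl}-2,3-dihydrobenzofuran-3-yl 3-methylbutanoate | CON(C)C(=O)C[C@H]1Oc2ccc(C(C)=O)cc2[C@H]1OC(=O)CC(C)C | intermediate
8 | (2R,3R)-5-[(1S)-1-hydroxyethyl]-2-{2-[methoxy(methyl)amino]-2-oxoethyl}-2,3-dihydrobenzofuran-3-yl 3-methylbutanoate | CON(C)C(=O)C[C@H]1Oc2ccc([C@H](C)O)cc2[C@H]1OC(=O)CC(C)C | intermediate
9 | 3-methylbut-2-enoic acid | CC(C)=CC(=O)O | starting material
10 | (1S)-1-[(2R,3R)-2-{2-[methoxy(methyl)amino]-2-oxoethyl}-3-(3-methylbutanoyloxy)-2,3-dihydrobenzofuran-5-yl]ethyl 3-methylbut-2-enoate | CON(C)C(=O)C[C@H]1Oc2ccc([C@H](C)OC(=O)C=C(C)C)cc2[C@H]1OC(=O)CC(C)C | intermediate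
11 | (1S)-1-[(2R,3R)-3-(3-methylbutanoyloxy)-2-(2-oxoethyl)-2,3-dihydrobenzofuran-5-yl]ethyl 3-methylbut-2-enoate | O=CC[C@H]1Oc2ccc([C@H](C)OC(=O)C=C(C)C)cc2[C@H]1OC(=O)CC(C)C | intermediate
12 | formaldehyde | C=O | starting material
13 | (1S)-1-[(2R,3R)-3-(3-methylbutanoyloxy)-2-[1-oxo-3-(pyrrolidin-1-yl)propan-2-yl]-2,3-dihydrobenzofuran-5-yl]ethyl 3-methylbut-2-enoate (both α-epimers) | O=CC(CN1CCCC1)[C@H]1Oc2ccc([C@H](C)OC(=O)C=C(C)C)cc2[C@H]1OC(=O)CC(C)C | intermediate
14 | (1S)-1-[(2R,3R)-3-(3-methylbutanoyloxy)-2-(3-oxoprop-1-en-2-yl)-2,3-dihydrobenzofuran-5-yl]ethyl 3-methylbut-2-enoate | C=C(C=O)[C@H]1Oc2ccc([C@H](C)OC(=O)C=C(C)C)cc2[C@H]1OC(=O)CC(C)C | target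

## Step count and least certain steps

Total step count: 8. Longest linear sequence: 8 steps (1 → 14).

Step 2 (key step). Three processes may interfere. Ionisation at the ring oxygen instead of the menthyl oxygen would let the arene add to an open, menthyloxy-stabilised cation and leave a benzylic menthyl ether instead of the lactone. Capture of the cation by the SnCl4-bound acetophenone ring may be too slow, so that proton loss from the cation or acid-promoted loss of the phenol wins. Over-ionisation of the new benzylic C–O bond would end in aromatisation. The fallback postpones the acetyl group. It sets out from 1, which with 4-bromophenol under the conditions of step 1 should give (4R,5R)-4-(4-bromophenoxy)-5-(l-menthyloxy)dihydrofuran-2(3H)-one F1. The bromoarene does not bind the Lewis acid, and rings of this kind close in the acid cyclisations used for 5-bromobenzofurans, so the SnCl4 treatment should give (3aR,8bR)-7-bromo-3a,8b-dihydrofuro[3,2-b]benzofuran-2(3H)-one F2. Stille coupling with tributyl(1-ethoxyvinyl)stannane (Pd(PPh3)4, toluene, 90 °C) should give (3aR,8bR)-7-(1-ethoxyethenyl)-3a,8b-dihydrofuro[3,2-b]benzofuran-2(3H)-one F3, and dilute aqueous HCl in THF should hydrolyse the enol ether, so that the route is rejoined at 4.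

Step 8. The enamine of 11 has the ring oxygen in the β-position, so expulsion of the aryloxide (opening of ring B) may compete with the Mannich reaction, and the product enal may add the amine catalyst. The fallback separates enol formation from C–C bond formation. It sets out from 11, which with TMSOTf/Et3N (CH2Cl2, −78 °C) should give the trimethylsilyl enol ether F4 without a free enolate or enamine. Dimethylmethyleneiminium iodide in CH2Cl2 should then give the α-(dimethylaminomethyl) aldehyde F5 by a Mukaiyama–Mannich reaction. Quaternisation with MeI and treatment with NaHCO3 (Hofmann-type elimination) should return the route at 14.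

Step 1. 4-Acetylphenoxide is a weak nucleophile and a good leaving group, so the addition may be reversible with an unfavourable balance. Prolonged exposure to base may also epimerise the acetal carbon of 1 through its dienolate. The fallback masks the ketone so that the phenoxide becomes more nucleophilic and a poorer leaving group. It sets out from 2, which with ethylene glycol and TsOH (toluene, water removal) should give 4-(2-methyl-1,3-dioxolan-2-yl)phenol F6. Addition to 1 under the conditions of step 1 should give the ketal-protected trans adduct F7, and PPTS in wet acetone should remove the dioxolane, which is far more labile than the lactone acetal, to rejoin the route at 3.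

Step 3. The cis hydroxy amide may close back to the lactone during work-up or before acylation is complete, and methyl transfer from aluminium to the ketone is a possible side reaction. The fallback uses an amide that is not activated towards re-lactonisation and needs no aluminium reagent. It sets out from 4, which with pyrrolidine (THF, 40 °C) should give 2-[(2R,3R)-5-acetyl-3-hydroxy-2,3-dihydrobenzofuran-2-yl]-1-(pyrrolidin-1-yl)ethanone F8. The operations of steps 4, 5 and 6 should then give the isovalerate F9, the (S)-carbinol F10 and the senecioate F11. Cp2Zr(H)Cl also reduces such tertiary amides to aldehydes, so the route is rejoined at 11.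

## Further compounds

F1 | step 2 | (4R,5R)-4-(4-bromophenoxy)-5-(l-menthyloxy)dihydrofuran-2(3H)-one | O=C1C[C@@H](Oc2ccc(Br)cc2)[C@H](O[C@@H]2C[C@H](C)CC[C@H]2C(C)C)O1
F2 | step 2 | (3aR,8bR)-7-bromo-3a,8b-dihydrofuro[3,2-b]benzofuran-2(3H)-one | O=C1C[C@H]2Oc3ccc(Br)cc3[C@H]2O1
F3 | step 2 | (3aR,8bR)-7-(1-ethoxyethenyl)-3a,8b-dihydrofuro[3,2-b]benzofuran-2(3H)-one | O=C1C[C@H]2Oc3ccc(C(=C)OCC)cc3[C@H]2O1
F4 | step 8 | trimethylsilyl enol ether of 11 (E/Z mixture) | C[Si](C)(C)OC=C[C@H]1Oc2ccc([C@H](C)OC(=O)C=C(C)C)cc2[C@H]1OC(=O)CC(C)C
F5 | step 8 | α-(dimethylaminomethyl) derivative of 11 (both α-epimers) | CN(C)CC(C=O)[C@H]1Oc2ccc([C@H](C)OC(=O)C=C(C)C)cc2[C@H]1OC(=O)CC(C)C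
F6 | step 1 | 4-(2-methyl-1,3-dioxolan-2-yl)phenol | CC1(c2ccc(O)cc2)OCCO1
F7 | step 1 | (4R,5R)-5-(l-menthyloxy)-4-[4-(2-methyl-1,3-dioxolan-2-yl)phenoxy]dihydrofuran-2(3H)-one | O=C1C[C@@H](Oc2ccc(C3(C)OCCO3)cc2)[C@H](O[C@@H]2C[C@H](C)CC[C@H]2C(C)C)O1
F8 | step 3 | 2-[(2R,3R)-5-acetyl-3-hydroxy-2,3-dihydrobenzofuran-2-yl]-1-(pyrrolidin-1-yl)ethanone | O=C(C[C@H]1Oc2ccc(C(C)=O)cc2[C@H]1O)N1CCCC1
F9 | step 3 | (2R,3R)-5-acetyl-2-[2-oxo-2-(pyrrolidin-1-yl)ethyl]-2,3-dihydrobenzofuran-3-yl 3-methylbutanoate | O=C(C[C@H]1Oc2ccc(C(C)=O)cc2[C@H]1OC(=O)CC(C)C)N1CCCC1
F10 | step 3 | (2R,3R)-5-[(1S)-1-hydroxyethyl]-2-[2-oxo-2-(pyrrolidin-1-yl)ethyl]-2,3-dihydrobenzofuran-3-yl 3-methylbutanoate | O=C(C[C@H]1Oc2ccc([C@H](C)O)cc2[C@H]1OC(=O)CC(C)C)N1CCCC1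
F11 | step 3 | (1S)-1-[(2R,3R)-3-(3-methylbutanoyloxy)-2-[2-oxo-2-(pyrrolidin-1-yl)ethyl]-2,3-dihydrobenzofuran-5-yl]ethyl 3-methylbut-2-enoate | O=C(C[C@H]1Oc2ccc([C@H](C)OC(=O)C=C(C)C)cc2[C@H]1OC(=O)CC(C)C)N1CCCC1
A1 | alternative 1 | 1-[(2R,3R)-2-[3-(tert-butyldiphenylsilyloxy)prop-1-en-2-yl]-3-(4-methoxybenzyloxy)-2,3-dihydrobenzofuran-5-yl]ethanone | C=C(CO[Si](c1ccccc1)(c1ccccc1)C(C)(C)C)[C@H]1Oc2ccc(C(C)=O)cc2[C@H]1OCc1ccc(OC)cc1
A2 | alternative 1 | (2R,3R)-2-[3-(tert-butyldiphenylsilyloxy)prop-1-en-2-yl]-5-[(E)-2-ethoxyethenyl]-3-(4-methoxybenzyloxy)-2,3-dihydrofuran | C=C(CO[Si](c1ccccc1)(c1ccccc1)C(C)(C)C)[C@H]1OC(/C=C/OCC)=C[C@H]1OCc1ccc(OC)cc1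
A3 | alternative 1 | but-3-yn-2-one | CC(=O)C#C
A4 | alternative 2 | (2R,3R)-5-(2-methyl-1,3-dioxolan-2-yl)-2-(prop-1-en-2-yl)-2,3-dihydrobenzofuran-3-ol | C=C(C)[C@H]1Oc2ccc(C3(C)OCCO3)cc2[C@H]1O
A5 | alternative 2 | eight-membered cyclic ether in which O–CH=C(CH3)–CH2–O–CH2 bridges two ortho positions of the arene, with the 2-methyl-1,3-dioxolan-2-yl group para to the enol ether oxygen | CC1=COc2ccc(C3(C)OCCO3)cc2COC1
A6 | alternative 3 | (2R,3R)-5-acetyl-2-(prop-1-en-2-yl)-2,3-dihydrobenzofuran-3-yl 3-methylbutanoate | C=C(C)[C@H]1Oc2ccc(C(C)=O)cc2[C@H]1OC(=O)CC(C)C
A7 | alternative 3 | (3R,4R)-6-acetyl-3-hydroxy-2,2-dimethyl-3,4-dihydro-2H-chromen-4-yl 3-methylbutanoate | CC(=O)c1ccc2OC(C)(C)[C@H](O)[C@H](OC(=O)CC(C)C)c2c1
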